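I could not make the alpha flask rise by waiting, however I read it: 17.5 % at 3.00 h and 18.5 % at 20.0 h differ by 1 percentage point, with a scatter of 0.5 points on each reading. My decision was what to do with this flask at 20 h.

| flask | substrate | coupling partner | capture agent | precatalyst | temperature | remark | time |
|---|---|---|---|---|---|---|---|
| alpha | 0.80 M | 0.60 equiv | 0.24 M | 2.5 mol% | 100 °C | the very flask that is asked about, followed so far |  |
| beta | 0.80 M | 0.90 equiv | 0.24 M | 2.5 mol% | 106 °C | run made earlier |  |
| flask | 0.80 M | 0.600 equiv | 0.240 M | 2.5 mol% | 100 °C |  | 20 h |

alpha run (percent of the substrate charged)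

| time / h | product / % |
|---|---|
| 3.00 | 17.5 |
| 6.00 | 18.2 |
| 10.0 | 17.8 |
| 12.0 | 16.9 |
| 15.0 | 18.6 |
| 20.0 | 18.5 |

beta run (percent of the substrate charged)

| time / min | product / % |
|---|---|
| 15.0 | 5.8 |
| 30.0 | 11.7 |
| 50.0 | 15.5 |
| 60.0 | 17.2 |
| 80.0 | 18.5 |
| 90.0 | 17.3 |

(readings scatter by 0.5 percentage points)

- product is meant together with its crystals
- solid, in amounts per volume of the solution: crystals
- additions bring no volume worth counting
- steps thought possible: catalyst intermediate B -> free catalyst + product; coupling partner + precatalyst -> free catalyst + spent reagent; catalyst intermediate A + capture agent -> trapped intermediate; coupling partner + free catalyst <-> catalyst intermediate A; crystals <-> product; substrate + catalyst intermediate A <-> catalyst intermediate B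

- midnight: at 20 h add precatalyst, 100 % of the amount charged, then wait 6.0 h
- winter: change nothing and wait 6.0 h more
- noon: at 20 h raise the temperature by 10 K, then wait 6.0 h
- dawn: at 20 h add coupling partner, 100 % of the amount charged, then wait 6.0 h

1. product, in percent of the substrate first charged, at 20 h
2. the option that brings most further product ("none" if no option brings more than 2 percentage points) (midnight / winter / noon / dawn / none)
3. product present, in percent of the substrate first charged, after midnight
4. product present, in percent of the substrate first charged, after noon

The alpha readings averaged 17.9 % of the substrate, against 0.60 equiv of coupling partner charged, and the beta flask, at 0.90 equiv and 106 °C, ended at 18.5 % and 17.3 %. So I suspected the catalyst, of which alpha held 0.0200 M, far less than its 0.24 M of capture agent.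

Substrate and capture agent both react with catalyst intermediate A, so I treated each loss of catalyst as the end of a race between them. Taking alpha's catalyst as wholly lost, with a mean c(capture agent) of 0.230 M, I read 2.27 from those scattered readings for s: the logarithm of substrate charged over substrate left, times mean c(capture agent), divided by catalyst lost. This is a selectivity factor.

Waiting, heat and coupling partner add no catalyst, so I expected nothing from them. Midnight adds 0.0200 M of precatalyst, and I took the mean c(capture agent) during that second batch as 0.210 M, so s gave me 33.9 % of product. Alpha's readings were already level at 3.00 h, a time shorter than the 6.0 h on offer, so I chose to add precatalyst.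

The forecast said 18 % now (range 17.5 % to 18.5 %), midnight as best, 34 % after midnight (30 % to 36.5 %) and 18 % after noon (17.3 % to 19.5 %), on the ground that “Intermediate A is irreversibly trapped by the excess capture agent”.

The flask gave 18.0 % at 20 h, 33.4 % after midnight and 18.0 % after noon, and midnight was best, with 15 points against 0 points for winter and 0 points for dawn.

    catalyst intermediate B → free catalyst + product (k = 1.84 min⁻¹, Ea = 90.0 kJ mol⁻¹)
    coupling partner + precatalyst → free catalyst + spent reagent (k = 0.0607 M⁻¹ min⁻¹, Ea = 78.0 kJ mol⁻¹)
    catalyst intermediate A + capture agent → trapped intermediate (k = 1.05 M⁻¹ min⁻¹, Ea = 52.0 kJ mol⁻¹)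
    coupling partner + free catalyst ⇌ catalyst intermediate A (K = 1.17 M⁻¹, k = 5.75 M⁻¹ min⁻¹, Ea = 55.0 kJ mol⁻¹, ΔH = 32.0 kJ mol⁻¹)
    crystals ⇌ product, rate k5*(cs5 - [product]) while solid is left; crystals form when [product] > cs5 (solubility = 22.0 mM, k = 2.74 min⁻¹)
    substrate + catalyst intermediate A ⇌ catalyst intermediate B (K = 3.60 M⁻¹, k = 3.74 M⁻¹ min⁻¹, Ea = 85.0 kJ mol⁻¹, ΔH = −71.0 kJ mol⁻¹)
    (constants at 100 °C)

In this flask, trapped intermediate held 88.1 % of the catalyst by 2.00 h, when product stood at 15.9 %, and the step from catalyst intermediate B to product had by 4.00 h 99 % of its turnover up to 20 h behind it. From 10.0 h trapped intermediate held >99.9 %, and product was still 18.0 % at 200 h, with 82 % of the substrate left at 20.0 h. My s had promised 16 points from midnight, and the flask gave 15 points. For a neighbouring flask, the same flask charged with 0.096 M of capture agent, s gives 41.0 % of product; the computed result for that flask is 41.2 %.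

The earlier runs and the new flask stem from a simulated flask for substances that don't exist; scatter was added.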